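What Thursday's run left over for J and G, with E at 10 mM, stood at 3.00 h, the earliest reading, at J 14 % and G 9 %. The proposed steps let X and Q interconvert, send Q to J or D, send X to G or with E to L, and let G go to Z.

common to all: X 10 mM
- Wednesday's: Q 2.5 mM; E 2.5 mM; run made earlier
- Thursday's: Q 2.5 mM; E 10 mM; run made earlier
- flask: Q 2.50 mM; E 5.00 mM; time 15 h

| run | time / h | J / % | G / % |
|---|---|---|---|
| Wednesday's | 3.00 | 34 | 40 |
| Wednesday's | 6.00 | 35 | 40 |
| Wednesday's | 10.0 | 35 | 39 |
| Wednesday's | 12.0 | 36 | 39 |
| Wednesday's | 15.0 | 37 | 38 |
| Thursday's | 3.00 | 14 | 9 |
| Thursday's | 6.00 | 15 | 10 |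
| Thursday's | 10.0 | 16 | 11 |
| Thursday's | 12.0 | 16 | 14 |
| Thursday's | 15.0 | 12 | 12 |

(readings scatter by 1.5 percentage points)

1. share of J in J plus G at 50 s
2. share of J in J plus G at 25 min
3. share of J in J plus G at 15 h

Two chemists dispute the new flask, whose E charge is half of Thursday's. The one who made the forecast weighs the start by charges and rate constants, X being 80.0 % of the charge and Q 20.0 %, and she writes 30 %, 45 % and 52 % for the three times, saying of the early share “probably lower and very uncertain”.

Her colleague follows one molecule instead. Counting every J as Q's own, a Q charged on Thursday ended as J with chance 70.0 %, and an X charged ended as G with chance 11.2 %. The ratio is 6.22, which he calls the fork odds, J won per Q charged over G won per X charged, a selectivity factor, though the G reading carries a scatter of 1.5 percentage points and the odds carry it too. Assuming these odds hold at the start of the new flask and weighting them by its charges, he expects 60.9 % of J in J plus G, far from her 30 %. E amounts to 40.0 % of the X and Q together, less than X's 80.0 %, so he expects the X that E cannot take to feed G, and the share to fall toward the 49.3 % read on Wednesday at 15.0 h.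

The flask gives 63.7 % at 50 s, 49.9 % at 25 min and 48.4 % at 15 h, so the share falls as he said while her figures rise, and her early figure lies 34 points too low; her figure at 25 min stands within the tolerance, but there, ahead of the readings, her rising figures merely cross the falling flask, and the region her view keeps is the late one, among the readings from 3.00 h on that she reckoned from, where her figure at 15 h stands within the tolerance as well.

    X ⇌ Q (K = 0.120, k = 0.0440 min⁻¹)
    X → G (k = 0.0170 min⁻¹)
    Q → J (k = 0.130 min⁻¹)
    Q → D (k = 1.80 × 10⁻⁶ min⁻¹)
    G ⇌ Z (K = 0.120, k = 0.00630 min⁻¹)
    X + E → L (k = 25.0 M⁻¹ min⁻¹)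

In the flask J and G stand level at 0.393 h. With the same X and E but Q raised to 10 mM, the fork odds give 86.2 %, and that flask shows 85.8 % at 50 s.

The readings stem from a simulated flask on assumed constants, noise included.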